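**Plan**
Ring numbering used here: C1 ketone carbon, C2 the carbon bearing CH2CO2Me, C3 the vinylic CH, C4 the carbinol carbon, C5 the chain-bearing carbon, C6 the ring CH2.
Retrosynthesis cuts the C2=C3 enone bond and the C5–C6 bond: a [3+3] split into an acetone unit C6–C1–C2 (already carrying the acetate arm) and an enal unit C3–C4–C5 carrying the geranylgeranyl chain.
Enabling feature of the cyclohexenone ring: C1 (ketone) and C3 (a masked aldehyde carbon) are 1,5-related through C5, C4 is the α-carbon of that aldehyde, and C2 and C6 are both α to C1. Michael addition at C5, oxygenation at C4 and olefination at C3 can therefore follow one another in one flask.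
Forward: geranylgeraniol → bromide → C3-homologation to the skipped dienal; a phosphono β-keto acid is made from diethylphosphonoacetic acid; the one-flask cascade closes the only ring; methanolysis gives the target.
Stereochemistry: one chiral amine sets C5 (iminium face) and C4 (enamine face); delivery to the same face gives the cis pair; the chain E-alkenes come from geranylgeraniol.
Helpers, all lost again: CO2H on C6 (as CO2), phosphonate on C2 (as phosphate), benzoyl on O4 (last step).

Key step: step 8

Remark: the target is read as the (4R,5R) isomer in the numbering above (3R,4R in the systematic name), with OH and side chain cis; geranylgeranyl = (2E,6E,10E)-3,7,11,15-tetramethylhexadeca-2,6,10,14-tetraen-1-yl.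

**Step 1**
Reactants: 1 (2E,6E,10E)-geranylgeraniol
Product: 2 (2E,6E,10E)-geranylgeranyl bromide
Conditions: PBr3, Et2O, −10 °C
Reagents that add atoms: phosphorus tribromide, BrP(Br)Br
Why: Bromination of the primary allylic alcohol with PBr3 at low temperature is a direct displacement and should keep the 2E geometry without allylic transposition.

**Step 2**
Reactants: 2 geranylgeranyl bromide; 3 propargyl alcohol
Product: 4 (5E,9E,13E)-6,10,14,18-tetramethylnonadeca-5,9,13,17-tetraen-2-yn-1-ol
Conditions: 3, EtMgBr (2 equiv), THF, 0 °C to rt; CuCl (5 mol %); then 2, 50 °C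
Reagents that add atoms: none
Why: CuCl-catalysed alkynyl–allyl coupling of the bis-magnesium salt of propargyl alcohol with a primary allylic bromide should attack the unsubstituted allyl terminus and give the skipped enyne.

**Step 3**
Reactants: 4 enynol
Product: 5 (2E,5E,9E,13E)-6,10,14,18-tetramethylnonadeca-2,5,9,13,17-pentaen-1-ol
Conditions: LiAlH4, THF, 0 °C to 40 °C
Reagents that add atoms: none
Why: Hydroxyl-directed trans-hydroalumination of the propargylic alcohol should give only the 2E-allylic alcohol, and the isolated trisubstituted alkenes are inert to the hydride.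

**Step 4**
Reactants: 5 allylic alcohol
Product: 6 (2E,5E,9E,13E)-6,10,14,18-tetramethylnonadeca-2,5,9,13,17-pentaenal
Conditions: Dess–Martin periodinane, pyridine, CH2Cl2, 0 °C; used at once
Reagents that add atoms: none
Why: Dess–Martin oxidation of the primary allylic alcohol under buffered, non-enolising conditions should give the enal without moving the C5=C6 alkene into conjugation.

**Step 5**
Reactants: 7 diethylphosphonoacetic acid; 8 mono-tert-butyl malonate
Product: 9 tert-butyl 4-(diethoxyphosphoryl)-3-oxobutanoate
Conditions: 7, 1,1'-carbonyldiimidazole, THF, rt; then 8, MgCl2, Et3N, MeCN, rt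
Reagents that add atoms: none
Why: Acylation of the magnesium malonate half ester by the acyl imidazolide with loss of CO2 (decarboxylative Claisen condensation) is the standard route to β-keto esters and tolerates the phosphonate.

**Step 6**
Reactants: 9 tert-butyl 4-(diethoxyphosphoryl)-3-oxobutanoate; 10 methyl bromoacetate
Product: 11 1-tert-butyl 6-methyl 4-(diethoxyphosphoryl)-3-oxohexanedioate
Conditions: NaH, then n-BuLi, THF, 0 °C; then 10, −78 °C to 0 °C; aq. NH4Cl
Reagents that add atoms: none
Why: In the β-keto ester dianion the second, phosphonate-bearing carbanion is the more nucleophilic site (γ-alkylation of an acetoacetate dianion) and should take the bromoacetate; the new centre is of no consequence because it becomes sp2 in step 8.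

**Step 7**
Reactants: 11 tert-butyl methyl diester
Product: 12 4-(diethoxyphosphoryl)-6-methoxy-3,6-dioxohexanoic acid
Conditions: CF3CO2H, CH2Cl2, 0 °C; used crude and cold
Reagents that add atoms: none
Why: Acidolysis of the tert-butyl ester (loss of 2-methylpropene) frees the β-keto acid while methyl ester and phosphonate stay untouched; low temperature avoids early decarboxylation.

**Step 8**
Reactants: 6 skipped dienal; 12 phosphono β-keto acid
Product: 16 methyl 2-[(3R,4R)-3-(benzoyloxy)-4-geranylgeranyl-6-oxocyclohex-1-en-1-yl]acetate, via Michael adduct acid 13 (not isolated), via keto aldehyde 14 (not isolated), via benzoyloxy keto aldehyde 15 (not isolated)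
Conditions: (R)-α,α-diphenylprolinol trimethylsilyl ether (20 mol %), toluene, −10 °C to rt; then dibenzoyl peroxide, hydroquinone (10 mol %), THF, 0 °C; then LiCl, i-Pr2NEt, MeCN, 0 °C to rt
Reagents that add atoms: dibenzoyl peroxide, O=C(OOC(=O)c1ccccc1)c1ccccc1
Why: Proposed new method: the amine and enal 6 form an E-iminium ion, the enol of keto acid 12 adds through its CH2 carbon to the β-carbon (Michael addition, C5–C6 bond) and the adduct loses CO2; the enamine of aldehyde 14 then attacks dibenzoyl peroxide with its α-carbon (C4–O bond), and LiCl/amine finally triggers an intramolecular Horner–Wadsworth–Emmons olefination of the β-keto phosphonate carbon C2 with the aldehyde carbon C3 (C2=C3 bond), expelling diethyl phosphate. Closest known reaction types are the amine-catalysed Michael addition of β-keto esters and 4-phosphono acetoacetates to enals with ring closure by olefination, amine-catalysed decarboxylative additions of β-keto acids, and enamine α-benzoyloxylation of aldehydes with dibenzoyl peroxide; running them in one flask on one substrate is the untested part. The only ring closes in the 6-(enolendo)-exo-trig mode, the phosphonate-stabilised enolate carbon attacking the aldehyde carbonyl, and because C2 carries no second hydrogen the adduct can only collapse by phosphate loss to the endocyclic enone. C5 is controlled by the catalyst in the iminium ion (the diphenyl(silyloxy)methyl group blocks one face) and C4 by the same catalyst in the enamine, so carbon and oxygen enter the same face of the former E-alkene and end cis on the ring; the (R)-catalyst should give 4R,5R. The step needs 1,4- over 1,2-addition (secured by iminium activation), attack through the CH2 of 12 and not its hindered phosphonate carbon (secured by the higher enol content between ketone and acid), and oxygenation before ring closure (secured by withholding base until the peroxide is consumed).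

**Step 9**
Reactants: 16 benzoate
Product: 17 methyl 2-[(3R,4R)-3-hydroxy-4-geranylgeranyl-6-oxocyclohex-1-en-1-yl]acetate (target)
Conditions: K2CO3 (0.2 equiv), MeOH, 0 °C
Reagents that add atoms: none
Why: Base-catalysed transesterification removes the secondary benzoate as methyl benzoate, the methyl ester exchanges only with itself, and the low temperature should prevent epimerisation or double-bond migration.

**Compound list**
1 | (2E,6E,10E)-geranylgeraniol | OC/C=C(\C)CC/C=C(\C)CC/C=C(\C)CCC=C(C)C | starting material
2 | (2E,6E,10E)-geranylgeranyl bromide | BrC/C=C(\C)CC/C=C(\C)CC/C=C(\C)CCC=C(C)C | intermediate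
3 | propargyl alcohol | OCC#C | starting material
4 | (5E,9E,13E)-6,10,14,18-tetramethylnonadeca-5,9,13,17-tetraen-2-yn-1-ol | OCC#CC/C=C(\C)CC/C=C(\C)CC/C=C(\C)CCC=C(C)C | intermediate
5 | (2E,5E,9E,13E)-6,10,14,18-tetramethylnonadeca-2,5,9,13,17-pentaen-1-ol | OC/C=C/C/C=C(\C)CC/C=C(\C)CC/C=C(\C)CCC=C(C)C | intermediate
6 | (2E,5E,9E,13E)-6,10,14,18-tetramethylnonadeca-2,5,9,13,17-pentaenal | O=C/C=C/C/C=C(\C)CC/C=C(\C)CC/C=C(\C)CCC=C(C)C | intermediate
7 | diethylphosphonoacetic acid | CCOP(=O)(CC(=O)O)OCC | starting material
8 | mono-tert-butyl malonate | CC(C)(C)OC(=O)CC(=O)O | starting material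
9 | tert-butyl 4-(diethoxyphosphoryl)-3-oxobutanoate | CCOP(=O)(CC(=O)CC(=O)OC(C)(C)C)OCC | intermediate
10 | methyl bromoacetate | COC(=O)CBr | starting material
11 | 1-tert-butyl 6-methyl 4-(diethoxyphosphoryl)-3-oxohexanedioate (racemic) | CCOP(=O)(OCC)C(CC(=O)OC)C(=O)CC(=O)OC(C)(C)C | intermediate
12 | 4-(diethoxyphosphoryl)-6-methoxy-3,6-dioxohexanoic acid (racemic) | CCOP(=O)(OCC)C(CC(=O)OC)C(=O)CC(=O)O | intermediate
13 | methyl (6S,8E,12E,16E)-5-carboxy-3-(diethoxyphosphoryl)-9,13,17,21-tetramethyl-4-oxo-6-(2-oxoethyl)docosa-8,12,16,20-tetraenoate (mixture at C3 and C5) | O=CC[C@H](C/C=C(\C)CC/C=C(\C)CC/C=C(\C)CCC=C(C)C)C(C(=O)O)C(=O)C(CC(=O)OC)P(=O)(OCC)OCC | intermediate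
14 | methyl (6S,8E,12E,16E)-3-(diethoxyphosphoryl)-9,13,17,21-tetramethyl-4-oxo-6-(2-oxoethyl)docosa-8,12,16,20-tetraenoate (mixture at C3) | O=CC[C@H](C/C=C(\C)CC/C=C(\C)CC/C=C(\C)CCC=C(C)C)CC(=O)C(CC(=O)OC)P(=O)(OCC)OCC | intermediate
15 | methyl (6R,8E,12E,16E)-6-[(1R)-1-(benzoyloxy)-2-oxoethyl]-3-(diethoxyphosphoryl)-9,13,17,21-tetramethyl-4-oxodocosa-8,12,16,20-tetraenoate (mixture at C3) | O=C[C@H](OC(=O)c1ccccc1)[C@H](C/C=C(\C)CC/C=C(\C)CC/C=C(\C)CCC=C(C)C)CC(=O)C(CC(=O)OC)P(=O)(OCC)OCC | intermediate
16 | methyl 2-[(3R,4R)-3-(benzoyloxy)-6-oxo-4-[(2E,6E,10E)-3,7,11,15-tetramethylhexadeca-2,6,10,14-tetraen-1-yl]cyclohex-1-en-1-yl]acetate | COC(=O)CC1=C[C@H](OC(=O)c2ccccc2)[C@H](C/C=C(\C)CC/C=C(\C)CC/C=C(\C)CCC=C(C)C)CC1=O | intermediate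
17 | methyl 2-[(3R,4R)-3-hydroxy-6-oxo-4-[(2E,6E,10E)-3,7,11,15-tetramethylhexadeca-2,6,10,14-tetraen-1-yl]cyclohex-1-en-1-yl]acetate | COC(=O)CC1=C[C@H](O)[C@H](C/C=C(\C)CC/C=C(\C)CC/C=C(\C)CCC=C(C)C)CC1=O | target

**Count**
Total steps: 9. Longest linear sequence: 6 (steps 1, 2, 3, 4, 8, 9).

**Steps most likely to fail**

Step 8. Under amine catalysis the skipped C5=C6 alkene of 6 may migrate into conjugation through a trienamine before the Michael addition. Keto acid 12 may lose CO2 before it adds. The peroxide may oxidise the catalyst. The α-benzoyloxy aldehyde may epimerise before the ring closes. The fallback uses known chemistry, sets out from 5 and 11 and comes back at 14. Transesterification of 11 with 5 (toluene, 100 °C, DMAP cat.) should give the allyl β-keto ester F1. Iridium-catalysed decarboxylative allylic alkylation ([Ir(cod)Cl]2, BINOL-derived phosphoramidite, THF, 50 °C; the ligand enantiomer that gives 6R) forms the C5–C6 bond at the substituted allyl terminus and should give the branched vinyl ketone F2, with no enal exposed to an amine. 9-BBN then NaBO3 should hydroxylate only the terminal vinyl group to the primary alcohol F3. Dess–Martin oxidation then gives 14. From 14 the α-benzoyloxylation and the LiCl/amine olefination of step 8 are run in separate flasks, through isolated 15, to 16.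

Step 2. Attack at the substituted allyl terminus (SN2' pathway) may give the branched isomer, and the 2E geometry may erode. The fallback sets out from 2 and comes back at 5. Stille coupling of 2 with (E)-3-(tributylstannyl)prop-2-en-1-ol (Pd2(dba)3, tri(2-furyl)phosphine, THF, 50 °C) joins the allyl carbon to the vinyl carbon directly and should give 5 without passing through 4. It makes no new compound.

Step 9. Under methoxide the ring double bond may migrate toward the ester, or the γ-hydroxy enone may isomerise. The fallback sets out from 14 (step 8 stopped after its first stage and 14 isolated) and comes back at 17. L-Proline-catalysed α-aminoxylation with nitrosobenzene should give the α-(phenylaminooxy) keto aldehyde F4 with the same 4R sense. LiCl/i-Pr2NEt closes the ring to the anilinooxy enone F5. Cu(OAc)2 (cat.) in MeOH then cleaves the N–O bond under neutral conditions to 17, so no ester has to be removed with base.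

**Further compounds**
F1 | step 8 | 6-methyl 1-[(2E,5E,9E,13E)-6,10,14,18-tetramethylnonadeca-2,5,9,13,17-pentaen-1-yl] 4-(diethoxyphosphoryl)-3-oxohexanedioate | CCOP(=O)(OCC)C(CC(=O)OC)C(=O)CC(=O)OC/C=C/C/C=C(\C)CC/C=C(\C)CC/C=C(\C)CCC=C(C)C
F2 | step 8 | methyl (6R,8E,12E,16E)-3-(diethoxyphosphoryl)-6-ethenyl-9,13,17,21-tetramethyl-4-oxodocosa-8,12,16,20-tetraenoate | C=C[C@H](C/C=C(\C)CC/C=C(\C)CC/C=C(\C)CCC=C(C)C)CC(=O)C(CC(=O)OC)P(=O)(OCC)OCC
F3 | step 8 | methyl (6S,8E,12E,16E)-3-(diethoxyphosphoryl)-6-(2-hydroxyethyl)-9,13,17,21-tetramethyl-4-oxodocosa-8,12,16,20-tetraenoate | OCC[C@H](C/C=C(\C)CC/C=C(\C)CC/C=C(\C)CCC=C(C)C)CC(=O)C(CC(=O)OC)P(=O)(OCC)OCC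
F0 | step 2 | none | none
F4 | step 9 | methyl (6R,8E,12E,16E)-3-(diethoxyphosphoryl)-9,13,17,21-tetramethyl-4-oxo-6-[(1R)-2-oxo-1-(phenylaminooxy)ethyl]docosa-8,12,16,20-tetraenoate | O=C[C@H](ONc1ccccc1)[C@H](C/C=C(\C)CC/C=C(\C)CC/C=C(\C)CCC=C(C)C)CC(=O)C(CC(=O)OC)P(=O)(OCC)OCC
F5 | step 9 | methyl 2-[(3R,4R)-6-oxo-3-(phenylaminooxy)-4-[(2E,6E,10E)-3,7,11,15-tetramethylhexadeca-2,6,10,14-tetraen-1-yl]cyclohex-1-en-1-yl]acetate | COC(=O)CC1=C[C@H](ONc2ccccc2)[C@H](C/C=C(\C)CC/C=C(\C)CC/C=C(\C)CCC=C(C)C)CC1=O
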